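The vessel, stirred at constant volume and one temperature, takes the same charges dosed in different ways, and the meeting had to say which flask ends with the most isomer of the product.

| flask | starting material | partner | remark | time |
|---|---|---|---|---|
| Monday's | 2 mM | 1.8 mM | run made earlier |  |
| Wednesday's | 2 mM | 0.90 mM | run made earlier |  |
| Thursday's | 2 mM | 3.6 mM | run made earlier |  |
| dusk | 2.0 mM | 1.80 mM (fed, over 40 s) | all else is in the flask from the start; the feed brings no volume worth counting | 3.0 min |
| summer | 2.0 mM | 1.80 mM (in portions, 4, over 40 s) | first portion at the start, last at 40 s | 3.0 min |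
| autumn | 2.0 mM | 1.80 mM | everything together at the start | 3.0 min |
| dawn | 2.0 mM (fed, over 40 s) | 1.80 mM | all else is in the flask from the start; the feed brings no volume worth counting | 3.0 min |

| run | time / min | isomer of the product / % | target / % | starting material / % |
|---|---|---|---|---|
| Monday's | 0.500 | 8.0 | 38.3 | 50.1 |
| Monday's | 1.00 | 11.8 | 38.8 | 49.5 |
| Monday's | 1.50 | 10.2 | 37.3 | 49.3 |
| Monday's | 2.00 | 9.0 | 38.5 | 50.7 |
| Monday's | 2.50 | 10.1 | 39.2 | 51.0 |
| Monday's | 3.00 | 10.9 | 37.6 | 49.5 |
| Wednesday's | 0.500 | 7.8 | 25.5 | 69.4 |
| Wednesday's | 1.00 | 8.0 | 25.0 | 68.1 |
| Wednesday's | 1.50 | 6.9 | 24.6 | 67.6 |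
| Wednesday's | 2.00 | 6.6 | 23.2 | 68.0 |
| Wednesday's | 2.50 | 8.3 | 24.3 | 68.2 |
| Wednesday's | 3.00 | 7.6 | 23.5 | 68.1 |
| Thursday's | 0.200 | 9.9 | 39.8 | 51.9 |
| Thursday's | 0.667 | 12.8 | 54.9 | 30.8 |
| Thursday's | 1.00 | 14.2 | 55.4 | 31.2 |
| Thursday's | 1.50 | 13.6 | 54.6 | 31.5 |
| Thursday's | 2.50 | 15.4 | 53.5 | 31.3 |
| Thursday's | 3.00 | 15.1 | 54.9 | 30.8 |

(each reading ± 1 percentage point)

- which flask leads in amount of isomer of the product, in percent of the starting material charged ("all alike" within 1.5 percentage points) (dusk / summer / autumn / dawn / all alike)
- how much isomer of the product is there at the end, in percent of the starting material charged: dusk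
- how much isomer of the product is there at the end, in percent of the starting material charged: summer
- how much isomer of the product is there at the end, in percent of the starting material charged: autumn
- how much isomer of the product is there at the end, in percent of the starting material charged: dawn

- the numbers in the tables scatter by 1 percentage point (one standard deviation)

The analyst reported that starting material holds still within scatter after 0.667 min at the latest in the earlier runs, with the fraction left at the last reading being 49.5% on Monday, 68.1% on Wednesday and 30.8% on Thursday. She proposed to work with that fraction left, and to carry the isomer share, the selectivity of the turnover: isomer found divided by one minus the fraction left, pooled over those last readings, which reads 0.222. Taken alone, Wednesday gives 0.238 and Thursday 0.218, with partner charges a factor 4.00 apart. The meeting therefore asked how much starting material each dosing turns over.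

The process lead answered that starting material turned per mM of partner charged reads 0.709 on Wednesday, more than 0.384 on Thursday, so in these two runs the lower partner charge went further.

My own reckoning follows. Autumn repeats Monday's charges, which gives 11.2% of isomer. For partner kept as thin as on Wednesday, Wednesday's turnover per mM applied to the 1.80 mM of partner leaves 36.2% of starting material, hence 14.2% of isomer. I expect summer and dusk near that figure or above it. I rank dusk, summer, autumn, dawn: partner is fed steadily in dusk, comes in 4 portions in summer, and is charged at the start in autumn and dawn, and in dawn starting material is still being fed in.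

The forecast, unlike my ranking, put summer first, with dusk 12%, summer 12.7%, autumn 10.2% and dawn 5.7%, on the ground that “isomer follows total conversion”.

The flask gives 16.7% in dusk, 15.0% in summer, 10.7% in autumn and 4.70% in dawn, so dusk, not the forecast's summer, leads, by 1.7 percentage points, more than the margin of 1.5 points.

    tight pair ⇌ loose pair (K = 0.430, k = 1000 s⁻¹)
    starting material ⇌ tight pair (K = 0.00170, k = 0.0600 s⁻¹)
    partner → decomposed reagent (k = 0.0930 s⁻¹)
    partner + loose pair → isomer of the product (k = 2.30 × 10⁵ M⁻¹ s⁻¹)
    partner + tight pair → target (k = 3.30 × 10⁵ M⁻¹ s⁻¹)

Over the first 40 s, mean [partner] in dusk stood at 0.0796 mM, less than the 0.219 mM in autumn. The carried share turns dusk's 26.9% of starting material left into 16.2% of isomer. In the neighbour flask, dawn with 7.2 mM of partner, 57.7% of starting material left gives 9.39% of isomer, and that flask holds 8.90%.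

All runs were computed with made-up constants, and the scatter is random.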